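## Analysis of the target

Target 17 is an isoflavan quinone: a chroman, made of benzo ring A fused through C4a and C8a to a pyran ring (O1, C2, C3, C4), carries at C3 a 2,3-dimethoxy-1,4-benzoquinone (ring B, C1' to C6', joined through C5'). Ring A has oxygen on four neighbouring carbons, namely O1 on C8a, a free hydroxyl on C8 and methoxyls on C7 and C6, and C5 is its only aromatic CH. C3 is the single stereocentre and has the S configuration; it is bound to hydrogen, to the two methylene groups C2 and C4 and to the quinone carbon C5', so no heteroatom or carbonyl group next to it offers a handle for a conventional asymmetric reaction. The quinone is easily reduced, adds nucleophiles and is destroyed by base, and once it is in place H3 is allylic to C5'=C6' and vinylogously acidic, so the configuration can be lost through a quinone methide tautomer. The free C8 phenol lies on a very electron-rich ring and is itself open to oxidation. The difficulty is therefore threefold: to create C3 in one enantiomeric form, to keep it while ring B is introduced, and to tell the C8 oxygen from the two methoxylated ones. The strategy rests on the two CH2 arms of C3: when ring B is replaced in thought by a hydroxymethyl group, that group and C2–OH are identical, and C3 becomes the central carbon of a prochiral 2-benzylpropane-1,3-diol. Joining one of the two oxygens to C8a then closes the pyran ring and makes C3 stereogenic in the same event.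

## Retrosynthetic reasoning

**17 to 15 (through 16).** The C8 hydroxyl is carried as a benzyl ether to the end. Hydrogenolysis also reduces the quinone, giving hydroquinone 16, which is reoxidised mildly. Benzyl is chosen because it survives hydride reduction, the basic ring closure, the lithium acetylide and the thermolysis.

**15 to 13, and 13 to 12 plus 11.** Ring B is cut at C4'–C5' and C1'–C6'. This divides it into the four-carbon dimethoxy-enedione unit, which is dimethyl squarate 11, and a two-carbon unit, which is an ethynyl group on C3 (acetylide 12). An sp carbon on C3 does not acidify H3, and the Moore rearrangement of adduct 13 delivers the quinone at its final oxidation level without an external oxidant. The forward reactions must achieve mono-addition to one carbonyl of 11 and then six-ring, not five-ring, closure on heating.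

**12 to 10, 9 and 8.** The alkyne carbon C5' is the carbinol carbon of alcohol 8, and C6' is added by a one-carbon homologation of aldehyde 9. Aldehyde 9 is the one intermediate in which H3 is activated, being α to the formyl group with O1 placed as a β leaving group. The homologation is therefore run through dibromoalkene 10 by a non-basic Ramirez olefination. The Ohira–Bestmann alkynylation would be a step shorter but exposes 9 to a basic medium. Dibromoalkene 10 has the further merit of giving 12 directly.

**8 to 7 (key disconnection).** The bond O1–C8a is cut. A cut at O1–C2 or C3–C4 would leave a chiral open-chain fragment whose stereocentre needs its own synthesis. The cut at O1–C8a gives the achiral diol 7, in which the two hydroxymethyl arms are enantiotopic and C8a carries bromine. The forward reaction, the Ullmann-type etherification of step 5, must arylate one arm selectively under the control of a chiral ligand, so that ring closure and stereocentre arise together.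

**7 to 5 (through 6), and 5 to 3 plus 4.** The C3–C4 bond is cut as the C=C bond of a Knoevenagel product. Dimethyl malonate 4 supplies C3 and both arms as esters, and hydride reduction of alkylidene malonate 5 through saturated diester 6 gives the diol. This avoids the separate reduction and halogenation of aldehyde 3 and the double alkylation that an alkylation of 4 risks, and it is two operations from 3.

**3 to 2 and 1.** The benzyl ether and the C–Br bond are removed. Aldehyde 1 already holds the full oxygen pattern of ring A, with the oxygen that must end free present as the only hydroxyl. That hydroxyl directs bromine to the carbon between itself and the formyl-bearing carbon, the future C8a.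

## Alternatives that were turned down

Alternative 1: All of ring A is dismantled, at C4a–C8a, C5–C6 and C7–C8.
- Disconnection: the precursors are an open-chain diyne and a symmetrical diborylalkyne. In the diyne O1 carries an ethynyl group, C4 carries a second terminal alkyne and C3 already bears ring B as a dibenzyl-protected hydroquinone.
- Key step: a [2+2+2] cyclotrimerisation catalysed by CpCo(CO)2 would build ring A and the pyran ring at once and deliver (3S)-3-(2,5-dibenzyloxy-3,4-dimethoxyphenyl)-6,7-bis(pinacolatoboryl)chroman A1.
- For it: two rings form in a single operation, ring B travels as a robust hydroquinone ether so that no quinone annulation is needed, and boron marks the positions of the C6 and C7 oxygens.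
- Against it: A1 has hydrogen at C8, so the hydroxyl that characterises the target would have to be added later by a regioselective C–H oxygenation.
- Against it: the cyclotrimerisation does not create C3, which must be built into the diyne by a separate asymmetric C–C bond formation at an aryl-bearing carbon.
- Against it: alkynyl ethers with hydrogen β to oxygen fragment thermally to a ketene and an alkene in the temperature range of such cyclotrimerisations.
- Against it: after A1 there still follow two C–B oxidations, two O-methylations, the C8 oxygenation, deprotection and oxidation.
- Comparison: on the handling of ring B this plan is stronger than the chosen one, which must grow that ring late by a thermolysis. The chosen strategy offers in its place a ring A whose full oxygen pattern comes from the starting aldehyde, and a key step that itself creates the stereocentre.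

Alternative 2: The pyran ring is cut at C3–C4 and O1–C2.
- Disconnection: ring A becomes an ortho-quinone methide, released by base from a 2-(sulfonylmethyl)phenol, and C2, C3 and ring B come from an arylacetaldehyde.
- Key step: a chiral secondary amine turns the aldehyde into an enamine that adds to the methylene carbon of the quinone methide, and the phenol then closes onto the aldehyde. The product is the lactol (3S)-8-benzyloxy-3-(2,5-dibenzyloxy-3,4-dimethoxyphenyl)-6,7-dimethoxychroman-2-ol A2, formed as both C2 epimers. Removal of the lactol hydroxyl from A2, debenzylation and oxidation would finish.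
- For it: it is the shortest and most convergent of the four plans and is catalytic in the chiral component. On step count it beats the chosen route.
- Against it: in A2 and its open hydroxy-aldehyde form C3 is α to a carbonyl group and benzylic to an electron-rich ring, the most acidic environment this carbon can have. The amine that created the centre can re-form the enamine of the product and erase it.
- Against it: arylacetaldehydes self-condense readily, and their conjugated enamines are sluggish nucleophiles.
- Against it: the ionic reduction of A2 passes through an oxocarbenium ion that can lose H3 to an achiral enol ether with a C2=C3 bond.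
- Comparison: the chosen route is longer, but its stereocentre is created with only CH2 groups around it. Its one intermediate with an activated H3, aldehyde 9, lacks the aryl group and meets no base.

Alternative 3: The cut is C4–C4a.
- Disconnection: O1–C2, the C3 stereocentre and ring B are assembled first in an open-chain sulfone whose ring A part carries bromine at C4a and hydrogen at C5.
- Key step: a hindered lithium amide would remove the proton α to sulfur (C4) and H5. Loss of bromide gives the C4a≡C5 aryne, the tethered carbanion adds to C4a, and C5 is protonated. The product is (3S)-8-benzyloxy-3-(2,5-dibenzyloxy-3,4-dimethoxyphenyl)-6,7-dimethoxy-4-(phenylsulfonyl)chroman A3, formed as both C4 epimers. The sulfonyl group of A3 is then removed reductively.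
- For it: a C–C bond is made to a ring A position that electrophilic chemistry reaches poorly, the tether fixes the regiochemistry, and ring B is carried intact into A3.
- Against it: as in alternative 1, the key step does not create C3.
- Against it: an excess of a very strong base meets three benzyl ethers (benzylic metalation, Wittig rearrangement) and a benzylic H3, and the amide can also intercept the aryne.
- Against it: the sulfone costs steps for its introduction and for its removal from A3, and A3 carries a useless C4 stereocentre on the way.
- Comparison: it is longer and harsher than the chosen route. Its one advantage, shared with alternatives 1 and 2, is that no late quinone annulation is needed. The chosen key step uses carbonate as its only base and sets the configuration catalytically.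

Key step: step 5

Remark: which antipode of the diamine ligand leads to the S alcohol 8 cannot be predicted with confidence for this diol. The route assumes that one of the two available antipodes does so, to be settled in the first run of step 5.

## Route

Step 1
Reactants: 1 3-hydroxy-4,5-dimethoxybenzaldehyde
Product: 2 2-bromo-3-hydroxy-4,5-dimethoxybenzaldehyde
Conditions: Br2 (1.05 equiv), NaOAc, Fe powder (cat.), AcOH, rt
Reagents that add atoms: bromine, BrBr
Why: Electrophilic aromatic bromination; C2 is activated by the ortho hydroxyl and the para methoxyl at C5, and the same buffered conditions place bromine between the hydroxyl and formyl groups of closely related 3-hydroxy-4-alkoxybenzaldehydes.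

Step 2
Reactants: 2 2-bromo-3-hydroxy-4,5-dimethoxybenzaldehyde
Product: 3 3-benzyloxy-2-bromo-4,5-dimethoxybenzaldehyde
Conditions: BnBr, K2CO3, DMF, 40 °C
Reagents that add atoms: benzyl bromide, BrCc1ccccc1
Why: Williamson ether synthesis on the only nucleophile present; the benzyl ether should survive every later step and leave in step 10, where the quinone has to pass through its hydroquinone in any case.

Step 3
Reactants: 3 3-benzyloxy-2-bromo-4,5-dimethoxybenzaldehyde; 4 dimethyl malonate
Product: 5 dimethyl 2-[(3-benzyloxy-2-bromo-4,5-dimethoxyphenyl)methylidene]propanedioate
Conditions: piperidine (cat.), AcOH (cat.), toluene, reflux, Dean–Stark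
Reagents that add atoms: none
Why: Knoevenagel condensation; it forms the future C3–C4 bond directly from the aldehyde and cannot over-alkylate.

Step 4
Reactants: 5 dimethyl 2-[(3-benzyloxy-2-bromo-4,5-dimethoxyphenyl)methylidene]propanedioate
Product: 7 2-[(3-benzyloxy-2-bromo-4,5-dimethoxyphenyl)methyl]propane-1,3-diol, via saturated diester 6 (not isolated)
Conditions: NaBH4, THF–MeOH, 0 °C; then LiBH4 (THF solution), 0 °C to rt
Reagents that add atoms: none
Why: Conjugate hydride reduction of the alkylidene malonate, then reduction of both esters in the same flask; the aryl bromide and the benzyl ether are inert to NaBH4 and LiBH4, and the product is achiral with two identical arms.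

Step 5
Reactants: 7 2-[(3-benzyloxy-2-bromo-4,5-dimethoxyphenyl)methyl]propane-1,3-diol
Product: 8 [(3S)-8-benzyloxy-6,7-dimethoxychroman-3-yl]methanol
Conditions: CuI (10 mol %), C2-symmetric N,N'-dimethyl-1,2-diphenylethane-1,2-diamine (20 mol %, antipode chosen to give the S alcohol, see remark), Cs2CO3, MeCN, 40 °C, Ar
Reagents that add atoms: none
Why: Ullmann-type C–O coupling run as a desymmetrisation: Cs2CO3 and diamine-bound monovalent copper turn one hydroxymethyl arm into a copper alkoxide, the C–Br bond at C8a, held close by the benzylic tether, adds oxidatively to give an aryl trivalent-copper alkoxide chelate, and C–O reductive elimination forms O1–C8a. The pyran ring thus closes in a 6-exo sense at the aryl carbon, the only ring size the tether allows, and no bond at C3 is made or broken. C3 becomes stereogenic because the arms are enantiotopic: with the C2-symmetric diamine on copper the two possible chelates, which differ in where the spectator hydroxymethyl arm points, are diastereomeric, and the ligand antipode is chosen so that the favoured one leads to the S alcohol. The closest known reaction type is the enantioselective intramolecular O-arylation of 2-(2-halobenzyl)propane-1,3-diols to chroman-3-ylmethanols under CuI and a chiral diamine. The step needs enantiotopic-group selection, a single cyclisation and no loss of bromine by reduction. The substrate has one aryl halide, so the product cannot react again; six-ring closure should outrun intermolecular etherification at moderate dilution; and carbonate does not touch the benzyl ether. The benzyloxy group ortho to bromine crowds the oxidative addition and lies near the ligand, which is the main burden and the reason for keeping the temperature as low as conversion allows.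

Step 6
Reactants: 8 [(3S)-8-benzyloxy-6,7-dimethoxychroman-3-yl]methanol
Product: 9 (3R)-8-benzyloxy-6,7-dimethoxychroman-3-carbaldehyde
Conditions: Dess–Martin periodinane, NaHCO3, CH2Cl2, 0 °C to rt; crude product used at once
Reagents that add atoms: none
Why: Dess–Martin oxidation under buffered, non-basic conditions; the geometry at C3 is unchanged (the descriptor becomes R only because the formyl group now outranks C2), and the aldehyde is not chromatographed because H3 is α to the carbonyl with O1 as a β leaving group.

Step 7
Reactants: 9 (3R)-8-benzyloxy-6,7-dimethoxychroman-3-carbaldehyde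
Product: 10 (3S)-8-benzyloxy-3-(2,2-dibromoethenyl)-6,7-dimethoxychroman
Conditions: CBr4, PPh3, Zn, CH2Cl2, rt (reagent pre-formed); then 9, 0 °C
Reagents that add atoms: carbon tetrabromide, BrC(Br)(Br)Br
Why: Ramirez dibromo-olefination (first half of the Corey–Fuchs sequence); the Zn variant needs no amine or alkoxide base, so the aldehyde is consumed before it can enolise, and the product no longer has an activated H3.

Step 8
Reactants: 10 (3S)-8-benzyloxy-3-(2,2-dibromoethenyl)-6,7-dimethoxychroman; 11 dimethyl squarate
Product: 13 4-{[(3S)-8-benzyloxy-6,7-dimethoxychroman-3-yl]ethynyl}-4-hydroxy-2,3-dimethoxycyclobut-2-en-1-one (both epimers at the carbinol carbon), via lithium acetylide 12 (not isolated)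
Conditions: n-BuLi (2.0 equiv), THF, −78 to −20 °C; recool to −78 °C and transfer into 11 in THF; aq NH4Cl at −78 °C
Reagents that add atoms: none
Why: Second half of the Corey–Fuchs sequence (bromine–lithium exchange, Fritsch–Buttenberg–Wiechell shift, deprotonation) gives the acetylide, which adds 1,2 to one of the two equivalent carbonyls of the squarate; inverse addition at low temperature limits double addition, and the uncontrolled carbinol centre disappears in step 9.

Step 9
Reactants: 13 4-{[(3S)-8-benzyloxy-6,7-dimethoxychroman-3-yl]ethynyl}-4-hydroxy-2,3-dimethoxycyclobut-2-en-1-one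
Product: 15 5-[(3S)-8-benzyloxy-6,7-dimethoxychroman-3-yl]-2,3-dimethoxycyclohexa-2,5-diene-1,4-dione, via dienylketene 14 (not isolated)
Conditions: p-xylene (0.02 M, degassed), reflux (138 °C)
Reagents that add atoms: none
Why: Moore rearrangement: conrotatory opening of the cyclobutenone with the hydroxyl turning outward gives ketene 14 with the alkyne facing the ketene carbon, ring closure (C4'–C5') gives a six-membered diradical, and transfer of the hydroxyl hydrogen to C6' gives the quinone. An alkyl group on the alkyne terminus, as C3 is here, favours six-ring over five-ring closure; both epimers of 13 converge, and C3 is untouched because the carbon radical sits on C6', not on C5'.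

Step 10
Reactants: 15 5-[(3S)-8-benzyloxy-6,7-dimethoxychroman-3-yl]-2,3-dimethoxycyclohexa-2,5-diene-1,4-dione
Product: 17 5-[(3S)-8-hydroxy-6,7-dimethoxychroman-3-yl]-2,3-dimethoxycyclohexa-2,5-diene-1,4-dione, via hydroquinone 16 (not isolated)
Conditions: H2 (1 atm), Pd/C, EtOAc, rt; filter under Ar; then Ag2O, Na2SO4, Et2O–EtOAc, rt
Reagents that add atoms: none
Why: Hydrogenolysis of the aryl benzyl ether with reduction of the quinone to its hydroquinone, then selective reoxidation; Ag2O should oxidise the hydroquinone, whose oxidation potential is far below that of the isolated ring A phenol, and the neutral conditions leave H3 alone.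

## Compound list

1 | 3-hydroxy-4,5-dimethoxybenzaldehyde | COc1cc(C=O)cc(O)c1OC | starting material
2 | 2-bromo-3-hydroxy-4,5-dimethoxybenzaldehyde | COc1cc(C=O)c(Br)c(O)c1OC | intermediate
3 | 3-benzyloxy-2-bromo-4,5-dimethoxybenzaldehyde | COc1cc(C=O)c(Br)c(OCc2ccccc2)c1OC | intermediate
4 | dimethyl malonate | COC(=O)CC(=O)OC | starting material
5 | dimethyl 2-[(3-benzyloxy-2-bromo-4,5-dimethoxyphenyl)methylidene]propanedioate | COC(=O)C(=Cc1cc(OC)c(OC)c(OCc2ccccc2)c1Br)C(=O)OC | intermediate
6 | dimethyl 2-[(3-benzyloxy-2-bromo-4,5-dimethoxyphenyl)methyl]propanedioate (not isolated) | COC(=O)C(Cc1cc(OC)c(OC)c(OCc2ccccc2)c1Br)C(=O)OC | intermediate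
7 | 2-[(3-benzyloxy-2-bromo-4,5-dimethoxyphenyl)methyl]propane-1,3-diol | OCC(CO)Cc1cc(OC)c(OC)c(OCc2ccccc2)c1Br | intermediate
8 | [(3S)-8-benzyloxy-6,7-dimethoxychroman-3-yl]methanol | OC[C@H]1COc2c(cc(OC)c(OC)c2OCc3ccccc3)C1 | intermediate
9 | (3R)-8-benzyloxy-6,7-dimethoxychroman-3-carbaldehyde | O=C[C@H]1COc2c(cc(OC)c(OC)c2OCc3ccccc3)C1 | intermediate
10 | (3S)-8-benzyloxy-3-(2,2-dibromoethenyl)-6,7-dimethoxychroman | BrC(Br)=C[C@H]1COc2c(cc(OC)c(OC)c2OCc3ccccc3)C1 | intermediate
11 | dimethyl squarate (3,4-dimethoxycyclobut-3-ene-1,2-dione) | COC1=C(OC)C(=O)C1=O | starting material
12 | lithium [(3S)-8-benzyloxy-6,7-dimethoxychroman-3-yl]ethynide (not isolated) | [Li]C#C[C@H]1COc2c(cc(OC)c(OC)c2OCc3ccccc3)C1 | intermediate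
13 | 4-{[(3S)-8-benzyloxy-6,7-dimethoxychroman-3-yl]ethynyl}-4-hydroxy-2,3-dimethoxycyclobut-2-en-1-one (both epimers at the carbinol carbon) | COC1=C(OC)C(O)(C#C[C@H]2COc3c(cc(OC)c(OC)c3OCc4ccccc4)C2)C1=O | intermediate
14 | (3Z)-6-[(3S)-8-benzyloxy-6,7-dimethoxychroman-3-yl]-4-hydroxy-2,3-dimethoxyhexa-1,3-dien-5-yn-1-one (not isolated) | O=C=C(OC)/C(OC)=C(/O)C#C[C@H]1COc2c(cc(OC)c(OC)c2OCc3ccccc3)C1 | intermediate
15 | 5-[(3S)-8-benzyloxy-6,7-dimethoxychroman-3-yl]-2,3-dimethoxycyclohexa-2,5-diene-1,4-dione | COC1=C(OC)C(=O)C([C@H]2COc3c(cc(OC)c(OC)c3OCc4ccccc4)C2)=CC1=O | intermediate
16 | 5-[(3S)-8-hydroxy-6,7-dimethoxychroman-3-yl]-2,3-dimethoxybenzene-1,4-diol (not isolated) | COc1c(OC)c(O)c([C@H]2COc3c(cc(OC)c(OC)c3O)C2)cc1O | intermediate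
17 | 5-[(3S)-8-hydroxy-6,7-dimethoxychroman-3-yl]-2,3-dimethoxycyclohexa-2,5-diene-1,4-dione (CNP0269725.1) | COC1=C(OC)C(=O)C([C@H]2COc3c(cc(OC)c(OC)c3O)C2)=CC1=O | target

## Step count and least certain steps

Total step count: 10. Longest linear sequence: 10 steps, from 1 to 17; compounds 4 and 11 enter as purchased reagents.

**Step 5 (key step).** The electron-rich C–Br bond, flanked by the benzylic carbon and the benzyloxy group, may be activated only sluggishly. A higher temperature would then be needed, at which discrimination between the enantiotopic arms falls; arylation of the ligand nitrogen can also stall the catalyst. The fallback separates the two tasks; it sets out from 7 and returns at 8. Lipase-catalysed monoacetylation of 7 with vinyl acetate (lipase from Pseudomonas cepacia or from porcine pancreas, chosen by the arm it acylates) should give (2S)-2-[(3-benzyloxy-2-bromo-4,5-dimethoxyphenyl)methyl]-3-hydroxypropyl acetate F1. The free arm is capped at once (MOMCl, i-Pr2NEt, CH2Cl2, 0 °C) to give (2S)-2-[(3-benzyloxy-2-bromo-4,5-dimethoxyphenyl)methyl]-3-(methoxymethoxy)propyl acetate F2, which stops acyl migration between the arms. K2CO3 in MeOH removes the acetate to give (2R)-2-[(3-benzyloxy-2-bromo-4,5-dimethoxyphenyl)methyl]-3-(methoxymethoxy)propan-1-ol F3. Its single hydroxyl is closed onto the bromide without a chiral ligand (CuI, 3,4,7,8-tetramethyl-1,10-phenanthroline, Cs2CO3, toluene, 100 °C) to give (3R)-8-benzyloxy-6,7-dimethoxy-3-[(methoxymethoxy)methyl]chroman F4, and HCl in MeOH returns 8. The configuration is then fixed by the enzyme, and the ring-closure temperature no longer matters.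

**Step 7 (with the handling of aldehyde 9 from step 6).** Configuration at C3 may erode by enolisation, or by reversible β-elimination of the O1 phenoxide with ring opening and reclosure, while the aldehyde waits or meets the ylide and ZnBr2. The fallback sets out from crude 9 and returns at 16. Takai iodo-olefination (CrCl2, CHI3, THF, 0 °C), which is non-basic and fast, should give (3S)-8-benzyloxy-3-[(E)-2-iodoethenyl]-6,7-dimethoxychroman F5. Iodine–lithium exchange (t-BuLi, Et2O, −78 °C) and addition to 11 give 4-{(E)-2-[(3S)-8-benzyloxy-6,7-dimethoxychroman-3-yl]ethenyl}-4-hydroxy-2,3-dimethoxycyclobut-2-en-1-one F6. Heating in toluene opens the ring to a dienylketene, which closes by 6π-electrocyclisation and tautomerises to 5-[(3S)-8-benzyloxy-6,7-dimethoxychroman-3-yl]-2,3-dimethoxybenzene-1,4-diol F7. Hydrogenolysis (H2, Pd/C) gives 16, which is oxidised as in step 10. This removes the phosphorus ylide, the butyllithium-induced rearrangement and the diradical ring closure from the route.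

**Step 9.** The diradical may close to the five-membered ring (an alkylidenecyclopentenedione) or abstract hydrogen from the benzyl ether or the solvent in place of the hydroxyl hydrogen, giving reduced or oligomeric material. The fallback sets out from 12 and returns at 16. Acetylide 12 is quenched with aq NH4Cl in place of 11 to give (3S)-8-benzyloxy-3-ethynyl-6,7-dimethoxychroman F8. Hydrozirconation (Cp2Zr(H)Cl, THF) and I2 give the (E)-iodoalkene F5 of the preceding fallback, which is taken through F6 and F7 to 16 as described there; that ring closure is a closed-shell electrocyclisation.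

**Step 1.** Bromine may enter at C6, para to the hydroxyl, or twice. The fallback uses directed ortho-metalation; it sets out from 1 and returns at 2. The phenol is protected (MOMCl, i-Pr2NEt) as 3-(methoxymethoxy)-4,5-dimethoxybenzaldehyde F9. The formyl group is masked in the flask as its lithium α-amino alkoxide with lithium N,N,N'-trimethylethylenediamide, n-BuLi lithiates the position flanked by that group and the methoxymethoxy group, and BrCCl2CCl2Br followed by aqueous acid gives 2-bromo-3-(methoxymethoxy)-4,5-dimethoxybenzaldehyde F10. HCl in MeOH then gives 2.

**Step 10.** The freed ring A phenol, whose para position C5 is open, may be oxidised together with the hydroquinone, or may exchange redox state with the product quinone. The fallback goes from 15 directly to 17 without any redox change: BCl3 with pentamethylbenzene as cation scavenger, CH2Cl2, −78 °C, cleaves the aryl benzyl ether and leaves the quinone at its oxidation level. It makes no new compound.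

## Further compounds

F1 | step 5 | (2S)-2-[(3-benzyloxy-2-bromo-4,5-dimethoxyphenyl)methyl]-3-hydroxypropyl acetate | OC[C@@H](COC(C)=O)Cc1cc(OC)c(OC)c(OCc2ccccc2)c1Br
F2 | step 5 | (2S)-2-[(3-benzyloxy-2-bromo-4,5-dimethoxyphenyl)methyl]-3-(methoxymethoxy)propyl acetate | COCOC[C@@H](COC(C)=O)Cc1cc(OC)c(OC)c(OCc2ccccc2)c1Br
F3 | step 5 | (2R)-2-[(3-benzyloxy-2-bromo-4,5-dimethoxyphenyl)methyl]-3-(methoxymethoxy)propan-1-ol | COCOC[C@@H](CO)Cc1cc(OC)c(OC)c(OCc2ccccc2)c1Br
F4 | step 5 | (3R)-8-benzyloxy-6,7-dimethoxy-3-[(methoxymethoxy)methyl]chroman | COCOC[C@H]1COc2c(cc(OC)c(OC)c2OCc3ccccc3)C1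
F5 | step 7 | (3S)-8-benzyloxy-3-[(E)-2-iodoethenyl]-6,7-dimethoxychroman | I/C=C/[C@H]1COc2c(cc(OC)c(OC)c2OCc3ccccc3)C1
F6 | step 7 | 4-{(E)-2-[(3S)-8-benzyloxy-6,7-dimethoxychroman-3-yl]ethenyl}-4-hydroxy-2,3-dimethoxycyclobut-2-en-1-one (both epimers at the carbinol carbon) | COC1=C(OC)C(O)(/C=C/[C@H]2COc3c(cc(OC)c(OC)c3OCc4ccccc4)C2)C1=O
F7 | step 7 | 5-[(3S)-8-benzyloxy-6,7-dimethoxychroman-3-yl]-2,3-dimethoxybenzene-1,4-diol | COc1c(OC)c(O)c([C@H]2COc3c(cc(OC)c(OC)c3OCc4ccccc4)C2)cc1O
F8 | step 9 | (3S)-8-benzyloxy-3-ethynyl-6,7-dimethoxychroman | C#C[C@H]1COc2c(cc(OC)c(OC)c2OCc3ccccc3)C1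
F9 | step 1 | 3-(methoxymethoxy)-4,5-dimethoxybenzaldehyde | COCOc1cc(C=O)cc(OC)c1OC
F10 | step 1 | 2-bromo-3-(methoxymethoxy)-4,5-dimethoxybenzaldehyde | COCOc1c(Br)c(C=O)cc(OC)c1OC
F0 | step 10 | none | none
A1 | alternative 1 | (3S)-3-(2,5-dibenzyloxy-3,4-dimethoxyphenyl)-6,7-bis(pinacolatoboryl)chroman | COc1c(OC)c(OCc2ccccc2)cc([C@H]2COc3cc(B4OC(C)(C)C(C)(C)O4)c(B4OC(C)(C)C(C)(C)O4)cc3C2)c1OCc1ccccc1
A2 | alternative 2 | (3S)-8-benzyloxy-3-(2,5-dibenzyloxy-3,4-dimethoxyphenyl)-6,7-dimethoxychroman-2-ol (both C2 epimers) | COc1c(OC)c(OCc2ccccc2)cc([C@H]2C(O)Oc3c(cc(OC)c(OC)c3OCc3ccccc3)C2)c1OCc1ccccc1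
A3 | alternative 3 | (3S)-8-benzyloxy-3-(2,5-dibenzyloxy-3,4-dimethoxyphenyl)-6,7-dimethoxy-4-(phenylsulfonyl)chroman (both C4 epimers) | COc1c(OC)c(OCc2ccccc2)cc([C@H]2COc3c(cc(OC)c(OC)c3OCc3ccccc3)C2S(=O)(=O)c2ccccc2)c1OCc1ccccc1
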